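The target is cut at the O4'–C3'' bond of pyran ring D, leading back to unprotected (3R)-8,3'-diprenyl-7,2',4'-trihydroxyisoflavan 26. In one operation a flavin-dependent oxidocyclase of the berberine bridge enzyme family takes a hydride from C1'' of the 3'-prenyl group and closes ring D at O4'. The step exploits the B-ring resorcinol, whose O2'-H and O4'-H flank C3'. The 8-prenyl group of ring A has only 7-OH and the ether O1 as neighbours and stays open. Triol 26 is built from two copies of aldehyde 7, joined by an Evans alkylation that sets C3 and a Mitsunobu closure of ring C.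

Key step: step 17

Assumption: isoflavan numbering is used (O1, C2–C4, C4a, C5–C8, C8a; ring B primed; 3'-prenyl carbons C1''–C3''; prenyl = 3-methylbut-2-en-1-yl). The oxidocyclase of step 17 is taken to be a family member picked from a screening panel, so only the chemistry of the enzyme class is relied on.

Step 1
Reactants: 1 resorcinol
Product: 2 1,3-bis(methoxymethoxy)benzene
Conditions: NaH, MOMCl, DMF, 0 °C → rt
Reagents that add atoms: chloromethyl methyl ether (MOMCl), COCCl
Why: Williamson-type O-alkylation of both phenoxides gives base-stable acetals that also serve as directing groups for the lithiations of steps 2 and 3.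

Step 2
Reactants: 2 1,3-bis(methoxymethoxy)benzene; 3 prenyl bromide (1-bromo-3-methylbut-2-ene)
Product: 5 1,3-bis(methoxymethoxy)-2-prenylbenzene, via [2,6-bis(methoxymethoxy)phenyl]lithium 4 (not isolated)
Conditions: n-BuLi, THF, 0 °C → rt; CuI (10 mol %), 3, −78 °C → rt
Reagents that add atoms: n-butyllithium (lithium of 4), [Li]CCCC
Why: Directed ortho-metalation occurs at C2, the position flanked by both OMOM groups, and copper-catalysed SN2 coupling of aryllithium 4 at the primary carbon of the allylic bromide gives the linear prenyl arene.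

Step 3
Reactants: 5 1,3-bis(methoxymethoxy)-2-prenylbenzene
Product: 7 2,4-bis(methoxymethoxy)-3-prenylbenzaldehyde, via [2,4-bis(methoxymethoxy)-3-prenylphenyl]lithium 6 (not isolated)
Conditions: s-BuLi, TMEDA, THF, −78 °C; DMF, −78 → 0 °C; H2O
Reagents that add atoms: sec-butyllithium (lithium of 6), [Li]C(C)CC; N,N-dimethylformamide, CN(C)C=O
Why: Directed ortho-metalation at C4, run under kinetic conditions at −78 °C so that OMOM-complexed ring deprotonation outruns removal of the allylic-benzylic CH2 proton, is followed by Bouveault formylation of aryllithium 6 with DMF to give the aldehyde from which both fragments are made.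

Step 4
Reactants: 7 2,4-bis(methoxymethoxy)-3-prenylbenzaldehyde
Product: 8 2-hydroxy-4-(methoxymethoxy)-3-prenylbenzaldehyde
Conditions: MgBr2·OEt2, CH2Cl2–Et2O, 0 °C → rt; H2O
Reagents that add atoms: none
Why: Chelation-controlled acetal cleavage, in which Mg(II) bridges the formyl oxygen and the ortho acetal oxygen so that only the ortho MOM group is lost, marks the future O1 as the one oxygen that can be freed alone for ring-C closure, since a free O2' would otherwise close a dihydrobenzofuran in step 15.

Step 5
Reactants: 8 2-hydroxy-4-(methoxymethoxy)-3-prenylbenzaldehyde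
Product: 9 2-(allyloxy)-4-(methoxymethoxy)-3-prenylbenzaldehyde
Conditions: allyl bromide, K2CO3, DMF, 40 °C
Reagents that add atoms: allyl bromide, C=CCBr
Why: Williamson etherification of the chelated phenol gives an allyl ether that cannot migrate to a neighbouring alkoxide, survives hydride and enolate chemistry, and is later removed under neutral Pd(0) conditions that touch neither MOM nor prenyl groups.

Step 6
Reactants: 9 2-(allyloxy)-4-(methoxymethoxy)-3-prenylbenzaldehyde
Product: 10 [2-(allyloxy)-4-(methoxymethoxy)-3-prenylphenyl]methanol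
Conditions: NaBH4, MeOH, 0 °C
Reagents that add atoms: none
Why: Chemoselective borohydride 1,2-reduction of the aldehyde leaves both olefins and the acetal untouched.

Step 7
Reactants: 10 [2-(allyloxy)-4-(methoxymethoxy)-3-prenylphenyl]methanol
Product: 11 2-(allyloxy)-1-(bromomethyl)-4-(methoxymethoxy)-3-prenylbenzene
Conditions: CBr4, PPh3, CH2Cl2, 0 °C; used at once
Reagents that add atoms: carbon tetrabromide, BrC(Br)(Br)Br
Why: The Appel reaction converts the electron-rich benzylic alcohol into the bromide under neutral conditions that spare the MOM acetal and the olefins, and the labile bromide is used without storage.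

Step 8
Reactants: 7 2,4-bis(methoxymethoxy)-3-prenylbenzaldehyde
Product: 12 1-ethenyl-2,4-bis(methoxymethoxy)-3-prenylbenzene
Conditions: Ph3PCH3Br, KOt-Bu, THF, 0 °C → rt
Reagents that add atoms: methyltriphenylphosphonium bromide, C[P+](c1ccccc1)(c1ccccc1)c1ccccc1.[Br-]
Why: Wittig methylenation of the aromatic aldehyde with the non-stabilised ylide adds the second carbon of the arylacetic unit under basic conditions that leave the MOM acetals and the prenyl olefin alone.

Step 9
Reactants: 12 1-ethenyl-2,4-bis(methoxymethoxy)-3-prenylbenzene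
Product: 14 2-[2,4-bis(methoxymethoxy)-3-prenylphenyl]ethan-1-ol, via 9-{2-[2,4-bis(methoxymethoxy)-3-prenylphenyl]ethyl}-9-borabicyclo[3.3.1]nonane 13 (not isolated)
Conditions: 9-BBN (1.1 equiv), THF, 0 °C → rt; NaOH, H2O2, 0 °C → rt
Reagents that add atoms: 9-borabicyclo[3.3.1]nonane (9-BBN), C1CC2CCCC(C1)B2; hydrogen peroxide, OO
Why: In this Brown hydroboration–oxidation the bulky 9-BBN adds to the monosubstituted styrene olefin far faster than to the trisubstituted prenyl olefin and places boron on the terminal carbon, so alkaline peroxide oxidation of borane 13 gives the primary alcohol.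

Step 10
Reactants: 14 2-[2,4-bis(methoxymethoxy)-3-prenylphenyl]ethan-1-ol
Product: 16 2-[2,4-bis(methoxymethoxy)-3-prenylphenyl]acetic acid, via 2-[2,4-bis(methoxymethoxy)-3-prenylphenyl]acetaldehyde 15 (not isolated)
Conditions: TEMPO (cat.), PhI(OAc)2, MeCN–H2O, rt
Reagents that add atoms: water, O
Why: Oxoammonium (TEMPO) oxidation with PhI(OAc)2 as chlorine-free terminal oxidant takes the primary alcohol through aldehyde 15 and its hydrate to the acid without attacking the trisubstituted olefin or the protected arene.

Step 11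
Reactants: 16 2-[2,4-bis(methoxymethoxy)-3-prenylphenyl]acetic acid; 17 (R)-4-benzyl-2-oxazolidinone
Product: 19 (4R)-4-benzyl-3-{2-[2,4-bis(methoxymethoxy)-3-prenylphenyl]acetyl}-1,3-oxazolidin-2-one, via 2-[2,4-bis(methoxymethoxy)-3-prenylphenyl]acetic pivalic anhydride 18 (not isolated)
Conditions: PivCl, Et3N, THF, −20 °C; LiCl, 17, rt
Reagents that add atoms: pivaloyl chloride (pivaloyl group of 18), CC(C)(C)C(=O)Cl
Why: N-Acylation of the oxazolidinone through mixed anhydride 18 under LiCl/Et3N activation takes place at the less hindered arylacetyl carbonyl and avoids strong base.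

Step 12
Reactants: 19 arylacetyl imide; 11 2-(allyloxy)-1-(bromomethyl)-4-(methoxymethoxy)-3-prenylbenzene
Product: 21 (4R)-4-benzyl-3-{(2R)-3-[2-(allyloxy)-4-(methoxymethoxy)-3-prenylphenyl]-2-[2,4-bis(methoxymethoxy)-3-prenylphenyl]propanoyl}-1,3-oxazolidin-2-one, via the sodium (Z)-enolate of the arylacetyl imide 20 (not isolated)
Conditions: NaHMDS, THF, −78 °C; 11, −78 → −30 °C; cold AcOH quench
Reagents that add atoms: sodium hexamethyldisilazide (sodium of 20), C[Si](C)(C)[N-][Si](C)(C)C.[Na+]
Why: Evans asymmetric alkylation, in which the chelated (Z)-sodium enolate 20 is shielded on one face by the C4 benzyl group of the (R)-auxiliary so that bromide 11 is attacked from the open face, sets the future C3 as R (ranking C=O > aryl > CH2Ar > H).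

Step 13
Reactants: 21 alkylated imide
Product: 22 (2R)-3-[2-(allyloxy)-4-(methoxymethoxy)-3-prenylphenyl]-2-[2,4-bis(methoxymethoxy)-3-prenylphenyl]propan-1-ol
Conditions: LiBH4, MeOH (1 equiv), Et2O–THF, 0 °C
Reagents that add atoms: none
Why: Reductive cleavage of the imide with LiBH4 gives the primary alcohol and returns the auxiliary without enolisation, and the descriptor stays R because CH2OH takes the rank of the carbonyl carbon.

Step 14
Reactants: 22 allyl-protected alcohol
Product: 23 6-{(2R)-2-[2,4-bis(methoxymethoxy)-3-prenylphenyl]-3-hydroxypropyl}-3-(methoxymethoxy)-2-prenylphenol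
Conditions: Pd(PPh3)4 (cat.), morpholine, THF, rt
Reagents that add atoms: none
Why: In this Tsuji–Trost-type deallylation Pd(0) ionises only the aryl allyl ether and morpholine traps the π-allyl unit, while the prenyl groups, which carry no leaving group, and the MOM acetals are inert.

Step 15
Reactants: 23 phenol alcohol
Product: 24 (3R)-7,2',4'-tris(methoxymethoxy)-8,3'-diprenylisoflavan
Conditions: PPh3, DIAD, THF (high dilution), 0 °C → rt
Reagents that add atoms: none
Why: Intramolecular Mitsunobu etherification closes ring C by 6-exo-tet attack of the only free phenol on the activated primary carbinol, so the adjacent stereocentre C3 is not touched and stays R.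

Step 16
Reactants: 24 (3R)-7,2',4'-tris(methoxymethoxy)-8,3'-diprenylisoflavan
Product: 26 (3R)-8,3'-diprenyl-7,2',4'-trihydroxyisoflavan, via (3R)-7,2',4'-tris(trimethylsilyloxy)-8,3'-diprenylisoflavan 25 (not isolated)
Conditions: TMSOTf, 2,2'-bipyridyl, MeCN, 0 °C → rt; then H2O, rt
Reagents that add atoms: trimethylsilyl trifluoromethanesulfonate (silyl groups of 25), C[Si](C)(C)OS(=O)(=O)C(F)(F)F
Why: The silyl triflate–bipyridyl pair exchanges aryl MOM ethers for TMS ethers without free Brønsted acid and water then hydrolyses tris-silyl ether 25, so the three ortho-prenylphenols are released under conditions that should not protonate the olefins and close dimethylchroman rings.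

Step 17
Reactants: 26 (3R)-8,3'-diprenyl-7,2',4'-trihydroxyisoflavan
Product: 28 (3R)-3-(5-hydroxy-2,2-dimethyl-2H-chromen-6-yl)-8-prenylchroman-7-ol (target), via the B-ring ortho-quinone methide 27 (not isolated)
Conditions: FAD-dependent BBE-like oxidocyclase (cannabichromenic acid synthase / daurichromenic acid synthase family, variant selected for 26), air, catalase, citrate–phosphate buffer pH 6, 5% DMSO, hydroxypropyl-β-cyclodextrin, 30 °C, dark; EtOAc extraction, SiO2
Reagents that add atoms: none
Why: The enzyme-bound FAD accepts a hydride from C1'' (the benzylic and allylic CH2 of the 3'-prenyl group) while an active-site base takes the O4' proton, giving ortho-quinone methide 27 (C4'=O, C3'=C1''–C2''=C3''), and O2 reoxidises the reduced flavin to give H2O2, which catalase removes. The closest known reaction type is the oxidocyclisation of ortho-geranyl and ortho-prenyl resorcinols to 2,2-dialkyl-2H-chromenes by cannabichromenic acid synthase, daurichromenic acid synthase and their microbial homologues; 26 is a new substrate for this class, so a variant that accepts it has to be found by panel screening or directed evolution. Ring D closes by oxa-6π electrocyclisation of 27, which forms the O4'–C3'' bond and restores B-ring aromaticity. No stereocentre is created (C3'' carries two methyl groups) and C3 is remote and untouched. The step needs site selectivity between the two prenyl groups and between O4' and O2'. The substrate offers one true resorcinol (ring B, free OH on both sides of the prenyl group, as in the native substrates), whereas the 8-prenyl group has the ring-C ether O1 on one side and O2' is crowded by the C3 chroman substituent, so binding of ring B over the flavin with the base at the exposed O4' is the expected productive pose, a discrimination that chemical hydride acceptors such as DDQ cannot make.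

Compound list
1 | resorcinol | Oc1cccc(O)c1 | starting material
2 | 1,3-bis(methoxymethoxy)benzene | COCOc1cccc(OCOC)c1 | intermediate
3 | prenyl bromide | CC(C)=CCBr | starting material
4 | [2,6-bis(methoxymethoxy)phenyl]lithium | [Li]c1c(OCOC)cccc1OCOC | intermediate
5 | 1,3-bis(methoxymethoxy)-2-prenylbenzene | COCOc1cccc(OCOC)c1CC=C(C)C | intermediate
6 | [2,4-bis(methoxymethoxy)-3-prenylphenyl]lithium | [Li]c1ccc(OCOC)c(CC=C(C)C)c1OCOC | intermediate
7 | 2,4-bis(methoxymethoxy)-3-prenylbenzaldehyde | O=Cc1ccc(OCOC)c(CC=C(C)C)c1OCOC | intermediate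
8 | 2-hydroxy-4-(methoxymethoxy)-3-prenylbenzaldehyde | O=Cc1ccc(OCOC)c(CC=C(C)C)c1O | intermediate
9 | 2-(allyloxy)-4-(methoxymethoxy)-3-prenylbenzaldehyde | O=Cc1ccc(OCOC)c(CC=C(C)C)c1OCC=C | intermediate
10 | [2-(allyloxy)-4-(methoxymethoxy)-3-prenylphenyl]methanol | OCc1ccc(OCOC)c(CC=C(C)C)c1OCC=C | intermediate
11 | 2-(allyloxy)-1-(bromomethyl)-4-(methoxymethoxy)-3-prenylbenzene | BrCc1ccc(OCOC)c(CC=C(C)C)c1OCC=C | intermediate
12 | 1-ethenyl-2,4-bis(methoxymethoxy)-3-prenylbenzene | C=Cc1ccc(OCOC)c(CC=C(C)C)c1OCOC | intermediate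
13 | 9-{2-[2,4-bis(methoxymethoxy)-3-prenylphenyl]ethyl}-9-borabicyclo[3.3.1]nonane | C1CC2CCCC(C1)B2CCc1ccc(OCOC)c(CC=C(C)C)c1OCOC | intermediate
14 | 2-[2,4-bis(methoxymethoxy)-3-prenylphenyl]ethan-1-ol | OCCc1ccc(OCOC)c(CC=C(C)C)c1OCOC | intermediate
15 | 2-[2,4-bis(methoxymethoxy)-3-prenylphenyl]acetaldehyde | O=CCc1ccc(OCOC)c(CC=C(C)C)c1OCOC | intermediate
16 | 2-[2,4-bis(methoxymethoxy)-3-prenylphenyl]acetic acid | OC(=O)Cc1ccc(OCOC)c(CC=C(C)C)c1OCOC | intermediate
17 | (R)-4-benzyl-2-oxazolidinone | O=C1N[C@H](Cc2ccccc2)CO1 | starting material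
18 | 2-[2,4-bis(methoxymethoxy)-3-prenylphenyl]acetic pivalic anhydride | CC(C)(C)C(=O)OC(=O)Cc1ccc(OCOC)c(CC=C(C)C)c1OCOC | intermediate
19 | (4R)-4-benzyl-3-{2-[2,4-bis(methoxymethoxy)-3-prenylphenyl]acetyl}-1,3-oxazolidin-2-one | O=C1OC[C@@H](Cc2ccccc2)N1C(=O)Cc1ccc(OCOC)c(CC=C(C)C)c1OCOC | intermediate
20 | sodium (Z)-enolate of the arylacetyl imide | O=C1OC[C@@H](Cc2ccccc2)N1/C([O-])=C/c1ccc(OCOC)c(CC=C(C)C)c1OCOC.[Na+] | intermediate
21 | (4R,2'R)-alkylated imide | O=C1OC[C@@H](Cc2ccccc2)N1C(=O)[C@H](Cc1ccc(OCOC)c(CC=C(C)C)c1OCC=C)c1ccc(OCOC)c(CC=C(C)C)c1OCOC | intermediate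
22 | (2R)-3-[2-(allyloxy)-4-(methoxymethoxy)-3-prenylphenyl]-2-[2,4-bis(methoxymethoxy)-3-prenylphenyl]propan-1-ol | OC[C@@H](c1ccc(OCOC)c(CC=C(C)C)c1OCOC)Cc1ccc(OCOC)c(CC=C(C)C)c1OCC=C | intermediate
23 | 6-{(2R)-2-[2,4-bis(methoxymethoxy)-3-prenylphenyl]-3-hydroxypropyl}-3-(methoxymethoxy)-2-prenylphenol | OC[C@@H](c1ccc(OCOC)c(CC=C(C)C)c1OCOC)Cc1ccc(OCOC)c(CC=C(C)C)c1O | intermediate
24 | (3R)-7,2',4'-tris(methoxymethoxy)-8,3'-diprenylisoflavan | COCOc1ccc2c(c1CC=C(C)C)OC[C@@H](c1ccc(OCOC)c(CC=C(C)C)c1OCOC)C2 | intermediate
25 | (3R)-7,2',4'-tris(trimethylsilyloxy)-8,3'-diprenylisoflavan | C[Si](C)(C)Oc1ccc2c(c1CC=C(C)C)OC[C@@H](c1ccc(O[Si](C)(C)C)c(CC=C(C)C)c1O[Si](C)(C)C)C2 | intermediate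
26 | (3R)-8,3'-diprenyl-7,2',4'-trihydroxyisoflavan | CC(C)=CCc1c(O)ccc2c1OC[C@@H](c1ccc(O)c(CC=C(C)C)c1O)C2 | intermediate
27 | B-ring ortho-quinone methide (C4'=O, (Z)-C3'=C1'', dimethylvinyl group cis to C4'=O), 3R | CC(C)=CCc1c(O)ccc2c1OC[C@@H](C1=C(O)/C(=C/C=C(C)C)C(=O)C=C1)C2 | intermediate
28 | (3R)-3-(5-hydroxy-2,2-dimethyl-2H-chromen-6-yl)-8-prenylchroman-7-ol | CC(C)=CCc1c(O)ccc2c1OC[C@@H](c1ccc3c(c1O)C=CC(C)(C)O3)C2 | target

Total step count: 17. Longest linear sequence: 13 steps (steps 1–7 and 12–17). The B-ring branch (steps 1–3 and 8–11) is equally long and joins at step 12.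

Steps most likely to fail

1. Step 17. The bulky, neutral isoflavan may not be accepted by the active site. It may also bind in a pose that presents the 8-prenyl group to the flavin or O2' to the closing carbon, and low solubility or product inhibition may stall turnover. In the fallback, ring D is built chemically on the B-ring fragment before the coupling, so no late site selection is needed. The fallback sets out from bromide 11 and auxiliary 17 and comes back at target 28. Commercial 2,4-dihydroxybenzaldehyde and 3-methylbut-2-enal are condensed (Ca(OH)2, MeOH, rt; aldol–dehydration and oxa-6π closure at the non-chelated 4-OH) to 5-hydroxy-2,2-dimethyl-2H-chromene-6-carbaldehyde F1. This is protected (NaH, MOMCl, DMF) as 5-(methoxymethoxy)-2,2-dimethyl-2H-chromene-6-carbaldehyde F2. The chromene olefin is a second styrene-type alkene, so hydroboration is avoided in the homologation. Wittig methoxymethylenation (Ph3P=CHOMe, THF) gives 6-(2-methoxyvinyl)-5-(methoxymethoxy)-2,2-dimethyl-2H-chromene F3. Brief hydrolysis (1 M HCl, THF, rt) gives 2-[5-(methoxymethoxy)-2,2-dimethyl-2H-chromen-6-yl]acetaldehyde F4. Pinnick oxidation with excess 2-methylbut-2-ene gives 2-[5-(methoxymethoxy)-2,2-dimethyl-2H-chromen-6-yl]acetic acid F5. Acylation of 17 under the conditions of step 11 gives the chromenylacetyl imide F6, and Evans alkylation with 11 under the conditions of step 12 gives the (2R)-alkylated chromenyl imide F7. LiBH4 reduction gives the (2R)-chromenyl propanol F8, and Pd(0) deallylation gives the (2R)-chromenyl phenol alcohol F9. Mitsunobu closure then gives the (3R)-7,2'-di-O-(methoxymethyl) derivative of the target, F10. Its two MOM groups are removed under the conditions of step 16 to give 28.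

2. Step 3, which feeds both fragments. The alkyllithium may remove the allylic-benzylic proton of the prenyl CH2 in competition with ring deprotonation. That would consume base and lead to side-chain functionalisation or olefin migration. In the fallback, the ring anion is generated by halogen–metal exchange instead of deprotonation, with the order of functionalisation changed. The fallback sets out from 2 and comes back at aryllithium 6. NBS in MeCN at 0 °C brominates 2, before any olefin is present, to 1-bromo-2,4-bis(methoxymethoxy)benzene F11. LDA at −78 °C then removes the proton between the two OMOM groups, and copper-catalysed coupling with 3 gives 1-bromo-2,4-bis(methoxymethoxy)-3-prenylbenzene F12. Br/Li exchange of F12 with n-BuLi at −78 °C, which is faster than any deprotonation, delivers 6. This is quenched with DMF as in step 3.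

3. Step 4. Discrimination between the ortho and para acetals may be incomplete, so that both are lost. The Lewis acid may also trigger closure of the liberated ortho-prenylphenol onto its olefin. In the fallback, selective protection of a free dihydroxyaldehyde replaces selective deprotection. The fallback sets out from 3 and comes back at 8. Commercial 2,4-dihydroxybenzaldehyde is C-prenylated with 3 in aqueous KOH at the carbon between the two oxygens to give 2,4-dihydroxy-3-prenylbenzaldehyde F13, which is separated from the 5-prenyl and O-prenyl isomers. Only the non-chelated 4-OH of F13 is then protected (MOMCl, K2CO3, acetone), which gives 8.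

Further compounds
F1 | step 17 | 5-hydroxy-2,2-dimethyl-2H-chromene-6-carbaldehyde | O=Cc1ccc2c(c1O)C=CC(C)(C)O2
F2 | step 17 | 5-(methoxymethoxy)-2,2-dimethyl-2H-chromene-6-carbaldehyde | O=Cc1ccc2c(c1OCOC)C=CC(C)(C)O2
F3 | step 17 | 6-(2-methoxyvinyl)-5-(methoxymethoxy)-2,2-dimethyl-2H-chromene (E/Z mixture) | COC=Cc1ccc2c(c1OCOC)C=CC(C)(C)O2
F4 | step 17 | 2-[5-(methoxymethoxy)-2,2-dimethyl-2H-chromen-6-yl]acetaldehyde | O=CCc1ccc2c(c1OCOC)C=CC(C)(C)O2
F5 | step 17 | 2-[5-(methoxymethoxy)-2,2-dimethyl-2H-chromen-6-yl]acetic acid | OC(=O)Cc1ccc2c(c1OCOC)C=CC(C)(C)O2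
F6 | step 17 | chromenylacetyl imide, (4R) | O=C1OC[C@@H](Cc2ccccc2)N1C(=O)Cc1ccc2c(c1OCOC)C=CC(C)(C)O2
F7 | step 17 | (2R)-alkylated chromenyl imide, (4R) | O=C1OC[C@@H](Cc2ccccc2)N1C(=O)[C@H](Cc1ccc(OCOC)c(CC=C(C)C)c1OCC=C)c1ccc2c(c1OCOC)C=CC(C)(C)O2
F8 | step 17 | (2R)-chromenyl propanol | OC[C@@H](c1ccc2c(c1OCOC)C=CC(C)(C)O2)Cc1ccc(OCOC)c(CC=C(C)C)c1OCC=C
F9 | step 17 | (2R)-chromenyl phenol alcohol | OC[C@@H](c1ccc2c(c1OCOC)C=CC(C)(C)O2)Cc1ccc(OCOC)c(CC=C(C)C)c1O
F10 | step 17 | (3R)-7,2'-di-O-(methoxymethyl) derivative of the target | COCOc1ccc2c(c1CC=C(C)C)OC[C@@H](c1ccc3c(c1OCOC)C=CC(C)(C)O3)C2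
F11 | step 3 | 1-bromo-2,4-bis(methoxymethoxy)benzene | COCOc1ccc(Br)c(OCOC)c1
F12 | step 3 | 1-bromo-2,4-bis(methoxymethoxy)-3-prenylbenzene | COCOc1ccc(Br)c(OCOC)c1CC=C(C)C
F13 | step 4 | 2,4-dihydroxy-3-prenylbenzaldehyde | O=Cc1ccc(O)c(CC=C(C)C)c1O
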